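**Retrosynthetic overview**

1. The acetate goes on last. Ring D (C13–C16 bond, exocyclic methylene, conjugated enone) comes from a Pd-catalysed Alder-ene cycloisomerisation of a 1,6-enyne on a cyclohex-4-enone. The C15 carbinol comes from CBS reduction of an ynone.
2. Quaternary C8 comes from C-acylation of a bicyclic enol ether made by Birch reduction of a 2-substituted 2,3-dihydrobenzofuran (key step). The ether stereocentre C6 steers C8, and its oxygen later becomes the lactone oxygen.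
3. The dihydrobenzofuran comes from intramolecular SNAr of a 2-fluorobenzyl carbinol. C6 is set by Felkin addition of the benzyl unit to an epoxy aldehyde.
4. Ring A (C4, C5, C10) comes from a Stork epoxynitrile cyclisation. Absolute configuration comes from one Sharpless epoxidation.
5. Ring order: epoxide, ring A, dihydrofuran on the arene, Birch to ring C, lactone, ring D.

Assumption: locants C1–C20 follow ent-kaurane numbering of the target (ring A C1–C5/C10, lactone C19–O–C6, C7 methylene, bicycle C8–C17); 1, 7 and 3-(trimethylsilyl)prop-2-ynoic acid are bought.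

**Route**

Step 1
Reactants: 1 5-iodopent-1-yne
Product: 4 (2E)-6-iodo-3-methylhex-2-en-1-ol, via alkenylalane 2 (not isolated), via lithium alanate 3 (not isolated)
Conditions: Me3Al (2.5 equiv), Cp2ZrCl2 (0.2 equiv), CH2Cl2, 0 °C to rt; n-BuLi, THF, −78 °C; (CH2O)n, −78 °C to rt; aq. HCl
Reagents that add atoms: trimethylaluminium C[Al](C)C; paraformaldehyde (as formaldehyde) C=O
Why: Negishi zirconium-catalysed carboalumination adds methyl and aluminium syn across the alkyne and the derived alanate is hydroxymethylated with retention, so only the (E)-trisubstituted allylic alcohol forms and no stereocentre is created.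

Step 2
Reactants: 4 (2E)-6-iodo-3-methylhex-2-en-1-ol
Product: 5 [(2R,3R)-3-(3-iodopropyl)-3-methyloxiran-2-yl]methanol
Conditions: Ti(OiPr)4 (10 mol%), D-(−)-diethyl tartrate (12 mol%), t-BuOOH, 4 Å MS, CH2Cl2, −20 °C
Reagents that add atoms: tert-butyl hydroperoxide CC(C)(C)OO
Why: Sharpless asymmetric epoxidation of an (E)-trisubstituted primary allylic alcohol is reliable, and D-(−)-tartrate gives the (2R,3R)-epoxide (the mirror sense of L-(+)-tartrate on geraniol), which fixes the future C5/C10 pair and the absolute configuration of the route.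

Step 3
Reactants: 5 [(2R,3R)-3-(3-iodopropyl)-3-methyloxiran-2-yl]methanol
Product: 6 (2S,3R)-3-(3-iodopropyl)-3-methyloxirane-2-carbaldehyde
Conditions: Dess–Martin periodinane, pyridine, CH2Cl2, 0 °C
Reagents that add atoms: none
Why: Dess–Martin oxidation gives the configurationally stable α,β-epoxy aldehyde under buffered non-basic conditions that leave the epoxide and the primary iodide untouched.

Step 4
Reactants: 6 (2S,3R)-3-(3-iodopropyl)-3-methyloxirane-2-carbaldehyde; 7 2-fluorobenzyl chloride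
Product: 10 (1R)-2-(2-fluorophenyl)-1-[(2R,3R)-3-(3-iodopropyl)-3-methyloxiran-2-yl]ethan-1-ol, via Grignard reagent 8 (not isolated), via benzyltitanium reagent 9 (not isolated)
Conditions: 7, Mg, Et2O; ClTi(OiPr)3, THF, −78 °C; 6, −78 to −20 °C; aq. HCl
Reagents that add atoms: none
Why: A non-chelating benzyltitanium reagent (Reetz type) adds through the Felkin–Anh/Cornforth transition state with the epoxide C–O bond anti to the incoming carbon, which gives the (1R)-carbinol that becomes C6.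

Step 5
Reactants: 10 (1R)-2-(2-fluorophenyl)-1-[(2R,3R)-3-(3-iodopropyl)-3-methyloxiran-2-yl]ethan-1-ol
Product: 12 (1R,2S,3R)-2-[(1R)-2-(2-fluorophenyl)-1-hydroxyethyl]-3-hydroxy-1,3-dimethylcyclohexane-1-carbonitrile, via alkylated epoxy nitrile 11 (not isolated)
Conditions: EtCN (1.1 equiv), LiN(iPr)2 (3.3 equiv), THF, −78 to 0 °C; aq. NH4Cl
Reagents that add atoms: propionitrile CCC#N
Why: Lithiated propionitrile alkylates the primary iodide and the re-formed nitrile anion then opens the epoxide at its secondary carbon with inversion (Stork epoxynitrile cyclisation, six-membered ring because the other epoxide carbon is fully substituted), the small cyano group taking the position syn to the axial methyl of the forming chair, which sets C4, C5 and C10 (the all-lithium aprotic medium is chosen to suppress Payne rearrangement).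

Step 6
Reactants: 12 (1R,2S,3R)-2-[(1R)-2-(2-fluorophenyl)-1-hydroxyethyl]-3-hydroxy-1,3-dimethylcyclohexane-1-carbonitrile
Product: 13 (1R,2S,3R)-2-[(2R)-2,3-dihydro-1-benzofuran-2-yl]-3-hydroxy-1,3-dimethylcyclohexane-1-carbonitrile
Conditions: KN(SiMe3)2 (2.2 equiv), THF/DMF, 70 °C; aq. NH4Cl
Reagents that add atoms: none
Why: Intramolecular nucleophilic aromatic substitution of the aryl fluoride by the secondary potassium alkoxide closes the five-membered ring without touching the carbinol carbon, so C6 keeps its configuration.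

Step 7
Reactants: 13 (1R,2S,3R)-2-[(2R)-2,3-dihydro-1-benzofuran-2-yl]-3-hydroxy-1,3-dimethylcyclohexane-1-carbonitrile
Product: 14 (1R,2S,3R)-2-[(2R)-2,3-dihydro-1-benzofuran-2-yl]-3-hydroxy-1,3-dimethylcyclohexane-1-carboxamide
Conditions: [PtH(PMe2OH)(PMe2O)2H] (2 mol%), EtOH/H2O, 80 °C
Reagents that add atoms: water O
Why: Platinum-catalysed nitrile hydration (Ghaffar–Parkins type) converts hindered tertiary nitriles to primary amides under neutral conditions, giving a carboxyl equivalent that survives dissolving metal, whereas a tertiary nitrile would be reductively cleaved.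

Step 8
Reactants: 14 (1R,2S,3R)-2-[(2R)-2,3-dihydro-1-benzofuran-2-yl]-3-hydroxy-1,3-dimethylcyclohexane-1-carboxamide
Product: 15 (1R,2S,3R)-3-hydroxy-1,3-dimethyl-2-[(2R)-2,3,4,7-tetrahydro-1-benzofuran-2-yl]cyclohexane-1-carboxamide
Conditions: Li, NH3(l), THF, t-BuOH, −78 °C; NH4Cl
Reagents that add atoms: none
Why: Birch reduction of the aryl alkyl ether keeps the oxygen- and alkyl-bearing carbons unsaturated, so the arene becomes a 1,4-diene whose tetrasubstituted enol ether (C8=C9) sits in a five-membered ring next to the C6 stereocentre and whose isolated C12=C13 alkene is placed for ring D.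

Step 9
Reactants: 15 (1R,2S,3R)-3-hydroxy-1,3-dimethyl-2-[(2R)-2,3,4,7-tetrahydro-1-benzofuran-2-yl]cyclohexane-1-carboxamide
Product: 18 (3R,3aS,4R,7aR)-4-hydroxy-4,7a-dimethyl-3-({(1S)-2-oxo-1-[3-(trimethylsilyl)prop-2-ynoyl]cyclohex-4-en-1-yl}methyl)hexahydro-2-benzofuran-1(3H)-one, via α-chloro ether 16 (not isolated), via hydroxy amide 17 (not isolated)
Conditions: TMSC≡CCO2H, (COCl)2, DMF (cat.), CH2Cl2, 0 °C, then evaporate; 15, ZnCl2 (0.2 equiv), CH2Cl2, −78 to −30 °C; 5% aq. oxalic acid, THF, 40 °C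
Reagents that add atoms: 3-(trimethylsilyl)prop-2-ynoic acid C[Si](C)(C)C#CC(=O)O; water O
Why: Proposed new method: Lewis-acid-assisted C-acylation of the cyclic enol ether (closest known type: Friedel–Crafts/Mukaiyama acylation of enol ethers) should occur at the nucleophilic β-carbon on the face anti to the bulky C2 substituent, as in alkylations of γ-substituted butyrolactone enolates, creating quaternary C8, after which hydrolysis of the α-chloro ether frees the C9 ketone and the C6 hydroxyl, which lactonises onto the cis amide with loss of ammonia.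

Step 10
Reactants: 18 (3R,3aS,4R,7aR)-4-hydroxy-4,7a-dimethyl-3-({(1S)-2-oxo-1-[3-(trimethylsilyl)prop-2-ynoyl]cyclohex-4-en-1-yl}methyl)hexahydro-2-benzofuran-1(3H)-one
Product: 19 (3R,3aS,4R,7aR)-4-hydroxy-3-({(1R)-1-[(1S)-1-hydroxy-3-(trimethylsilyl)prop-2-yn-1-yl]-2-oxocyclohex-4-en-1-yl}methyl)-4,7a-dimethylhexahydro-2-benzofuran-1(3H)-one
Conditions: (S)-1-methyl-3,3-diphenyltetrahydro-1H,3H-pyrrolo[1,2-c][1,3,2]oxazaborole (20 mol%), catecholborane, toluene, −78 °C
Reagents that add atoms: none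
Why: Corey–Bakshi–Shibata reduction is reagent-controlled for ynones in which the alkynyl group is the small and the quaternary carbon the large substituent, so the (S)-catalyst gives the C15 carbinol with the target configuration while the hindered ring ketone is left alone.

Step 11
Reactants: 19 (3R,3aS,4R,7aR)-4-hydroxy-3-({(1R)-1-[(1S)-1-hydroxy-3-(trimethylsilyl)prop-2-yn-1-yl]-2-oxocyclohex-4-en-1-yl}methyl)-4,7a-dimethylhexahydro-2-benzofuran-1(3H)-one
Product: 20 (3R,3aS,4R,7aR)-4-hydroxy-3-({(1R)-1-[(1R)-1-hydroxyprop-2-yn-1-yl]-2-oxocyclohex-4-en-1-yl}methyl)-4,7a-dimethylhexahydro-2-benzofuran-1(3H)-one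
Conditions: Bu4NF, AcOH, THF, 0 °C
Reagents that add atoms: none
Why: Buffered fluoride removes the alkynyl silyl group without the basic conditions that could trigger retro-aldol cleavage of the β-hydroxy ketone.

Step 12
Reactants: 20 (3R,3aS,4R,7aR)-4-hydroxy-3-({(1R)-1-[(1R)-1-hydroxyprop-2-yn-1-yl]-2-oxocyclohex-4-en-1-yl}methyl)-4,7a-dimethylhexahydro-2-benzofuran-1(3H)-one
Product: 21 (3R,3aS,4R,7aR)-4-hydroxy-3-{[(1R,5S,7R)-7-hydroxy-6-methylidene-2-oxobicyclo[3.2.1]oct-3-en-1-yl]methyl}-4,7a-dimethylhexahydro-2-benzofuran-1(3H)-one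
Conditions: Pd(OAc)2 (10 mol%), PPh3 (20 mol%), toluene, 70 °C
Reagents that add atoms: none
Why: Trost palladium-catalysed enyne cycloisomerisation (Alder-ene type) joins the internal alkyne carbon to C13 in a 5-exo sense and β-hydride elimination from C11 gives the exocyclic methylene together with the conjugated enone, the C13 bridgehead configuration being dictated by C8.

Step 13
Reactants: 21 (3R,3aS,4R,7aR)-4-hydroxy-3-{[(1R,5S,7R)-7-hydroxy-6-methylidene-2-oxobicyclo[3.2.1]oct-3-en-1-yl]methyl}-4,7a-dimethylhexahydro-2-benzofuran-1(3H)-one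
Product: 22 CNP0172716.1
Conditions: Ac2O, pyridine, 4-(dimethylamino)pyridine (cat.), CH2Cl2, 0 °C
Reagents that add atoms: acetic anhydride CC(=O)OC(C)=O
Why: Nucleophile-catalysed acetylation takes the secondary allylic alcohol while the hindered tertiary alcohol stays free.

**Compound list**

1 | 5-iodopent-1-yne | C#CCCCI | starting material
2 | (E)-(5-iodo-2-methylpent-1-en-1-yl)dimethylalumane | C[Al](C)/C=C(\C)CCCI | intermediate
3 | lithium butyl[(E)-5-iodo-2-methylpent-1-en-1-yl]dimethylaluminate | [Li+].CCCC[Al-](C)(C)/C=C(\C)CCCI | intermediate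
4 | (2E)-6-iodo-3-methylhex-2-en-1-ol | OC/C=C(\C)CCCI | intermediate
5 | [(2R,3R)-3-(3-iodopropyl)-3-methyloxiran-2-yl]methanol | OC[C@H]1O[C@]1(C)CCCI | intermediate
6 | (2S,3R)-3-(3-iodopropyl)-3-methyloxirane-2-carbaldehyde | O=C[C@H]1O[C@]1(C)CCCI | intermediate
7 | 2-fluorobenzyl chloride (1-(chloromethyl)-2-fluorobenzene) | Fc1ccccc1CCl | starting material
8 | (2-fluorobenzyl)magnesium chloride | Fc1ccccc1C[Mg]Cl | intermediate
9 | (2-fluorobenzyl)tri(propan-2-yloxy)titanium | CC(C)O[Ti](OC(C)C)(OC(C)C)Cc1ccccc1F | intermediate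
10 | (1R)-2-(2-fluorophenyl)-1-[(2R,3R)-3-(3-iodopropyl)-3-methyloxiran-2-yl]ethan-1-ol | O[C@H](Cc1ccccc1F)[C@H]1O[C@]1(C)CCCI | intermediate
11 | 5-{(2R,3R)-3-[(1R)-2-(2-fluorophenyl)-1-hydroxyethyl]-2-methyloxiran-2-yl}-2-methylpentanenitrile (both C2 epimers) | O[C@H](Cc1ccccc1F)[C@H]1O[C@]1(C)CCCC(C)C#N | intermediate
12 | (1R,2S,3R)-2-[(1R)-2-(2-fluorophenyl)-1-hydroxyethyl]-3-hydroxy-1,3-dimethylcyclohexane-1-carbonitrile | N#C[C@]1(C)CCC[C@@](C)(O)[C@@H]1[C@H](O)Cc1ccccc1F | intermediate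
13 | (1R,2S,3R)-2-[(2R)-2,3-dihydro-1-benzofuran-2-yl]-3-hydroxy-1,3-dimethylcyclohexane-1-carbonitrile | N#C[C@]1(C)CCC[C@@](C)(O)[C@@H]1[C@H]2Cc3ccccc3O2 | intermediate
14 | (1R,2S,3R)-2-[(2R)-2,3-dihydro-1-benzofuran-2-yl]-3-hydroxy-1,3-dimethylcyclohexane-1-carboxamide | NC(=O)[C@]1(C)CCC[C@@](C)(O)[C@@H]1[C@H]2Cc3ccccc3O2 | intermediate
15 | (1R,2S,3R)-3-hydroxy-1,3-dimethyl-2-[(2R)-2,3,4,7-tetrahydro-1-benzofuran-2-yl]cyclohexane-1-carboxamide | NC(=O)[C@]1(C)CCC[C@@](C)(O)[C@@H]1[C@H]2CC3=C(O2)CC=CC3 | intermediate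
16 | (1R,2S,3R)-2-{(2R,3aR)-7a-chloro-3a-[3-(trimethylsilyl)prop-2-ynoyl]-2,3,3a,4,7,7a-hexahydro-1-benzofuran-2-yl}-3-hydroxy-1,3-dimethylcyclohexane-1-carboxamide (C7a configuration open) | NC(=O)[C@]1(C)CCC[C@@](C)(O)[C@@H]1[C@H]2C[C@@]3(C(=O)C#C[Si](C)(C)C)CC=CCC3(Cl)O2 | intermediate
17 | (1R,2S,3R)-3-hydroxy-2-[(1R)-1-hydroxy-2-{(1S)-2-oxo-1-[3-(trimethylsilyl)prop-2-ynoyl]cyclohex-4-en-1-yl}ethyl]-1,3-dimethylcyclohexane-1-carboxamide | NC(=O)[C@]1(C)CCC[C@@](C)(O)[C@@H]1[C@H](O)C[C@@]2(C(=O)C#C[Si](C)(C)C)CC=CCC2=O | intermediate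
18 | (3R,3aS,4R,7aR)-4-hydroxy-4,7a-dimethyl-3-({(1S)-2-oxo-1-[3-(trimethylsilyl)prop-2-ynoyl]cyclohex-4-en-1-yl}methyl)hexahydro-2-benzofuran-1(3H)-one | C[Si](C)(C)C#CC(=O)[C@]1(C[C@H]2OC(=O)[C@]3(C)CCC[C@@](C)(O)[C@H]23)CC=CCC1=O | intermediate
19 | (3R,3aS,4R,7aR)-4-hydroxy-3-({(1R)-1-[(1S)-1-hydroxy-3-(trimethylsilyl)prop-2-yn-1-yl]-2-oxocyclohex-4-en-1-yl}methyl)-4,7a-dimethylhexahydro-2-benzofuran-1(3H)-one | C[Si](C)(C)C#C[C@@H](O)[C@]1(C[C@H]2OC(=O)[C@]3(C)CCC[C@@](C)(O)[C@H]23)CC=CCC1=O | intermediate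
20 | (3R,3aS,4R,7aR)-4-hydroxy-3-({(1R)-1-[(1R)-1-hydroxyprop-2-yn-1-yl]-2-oxocyclohex-4-en-1-yl}methyl)-4,7a-dimethylhexahydro-2-benzofuran-1(3H)-one | C#C[C@@H](O)[C@]1(C[C@H]2OC(=O)[C@]3(C)CCC[C@@](C)(O)[C@H]23)CC=CCC1=O | intermediate
21 | (3R,3aS,4R,7aR)-4-hydroxy-3-{[(1R,5S,7R)-7-hydroxy-6-methylidene-2-oxobicyclo[3.2.1]oct-3-en-1-yl]methyl}-4,7a-dimethylhexahydro-2-benzofuran-1(3H)-one | C=C1[C@@H]2C=CC(=O)[C@@](C[C@H]3OC(=O)[C@]4(C)CCC[C@@](C)(O)[C@H]34)(C2)[C@@H]1O | intermediate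
22 | CNP0172716.1, (1R,5S,7R)-1-{[(1R,3aR,7R,7aS)-7-hydroxy-3a,7-dimethyl-3-oxooctahydro-2-benzofuran-1-yl]methyl}-6-methylidene-2-oxobicyclo[3.2.1]oct-3-en-7-yl acetate | C=C1[C@@H]2C=CC(=O)[C@@](C[C@H]3OC(=O)[C@]4(C)CCC[C@@](C)(O)[C@H]34)(C2)[C@@H]1OC(C)=O | target

**Step count and risks**

Total steps: 13. Longest linear sequence: 13 steps (1 to 22); 7 enters at step 4 without prior steps.

The three steps most likely to fail:

Step 5. The nitrile anion must attack an epoxide carbon that carries the branched C6 carbinol, and the neighbouring alkoxide could open the epoxide first (Payne rearrangement), which would invert C5. The fallback sets out from 5 and comes back at 12, building ring A before the arene is attached. The same propionitrile alkylation and epoxide opening on 5 gives the diol nitrile F1. Dess–Martin oxidation gives the β-hydroxy aldehyde F2. Grignard reagent 8 adds to give the carbinol F3; chelation by the C10 alkoxide favours the unwanted C6 epimer, which does not matter here. A second Dess–Martin oxidation gives the ketone F4. Hydroxyl-directed reduction with Me4NBH(OAc)3 (Evans–Saksena, 1,3-anti) then delivers 12.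

Step 9. The acylation creates the C8 quaternary centre on a tetrasubstituted enol ether; the acid chloride could instead react with the primary amide, the facial control rests on analogy, and lactonisation of the hydroxy amide in oxalic acid is assumed. The fallback sets out from 15 and comes back at 18. A BF3·OEt2-mediated Mukaiyama-type aldol addition of the enol ether to 3-(trimethylsilyl)propynal (same anti approach), followed by the oxalic acid work-up, gives the propargylic carbinol lactone F5 as C15 epimers. MnO2 oxidation of the propargylic alcohol converges both epimers on ynone 18.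

Step 12. Palladium hydride may move the C12=C13 alkene into conjugation before it cyclises, and the ring closure has to form a bridged bicycle. The fallback sets out from 20 and comes back at 22. Bu3SnH with azobisisobutyronitrile adds a stannyl radical to the alkyne, and the vinyl radical closes 5-exo onto C13 to give the vinylstannane F6. HCl in ether removes tin to give the saturated bicyclic ketone F7. Ac2O/pyridine gives the acetate F8. Aerobic dehydrogenation with Pd(OCOCF3)2/DMSO/O2 in AcOH, possible only towards C11, then gives 22.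

**Further compounds**

F1 | step 5 | (1R,2S,3R)-3-hydroxy-2-(hydroxymethyl)-1,3-dimethylcyclohexane-1-carbonitrile | N#C[C@]1(C)CCC[C@@](C)(O)[C@@H]1CO
F2 | step 5 | (1R,2R,3R)-2-formyl-3-hydroxy-1,3-dimethylcyclohexane-1-carbonitrile | N#C[C@]1(C)CCC[C@@](C)(O)[C@@H]1C=O
F3 | step 5 | (1R,2S,3R)-2-[2-(2-fluorophenyl)-1-hydroxyethyl]-3-hydroxy-1,3-dimethylcyclohexane-1-carbonitrile (carbinol epimers) | N#C[C@]1(C)CCC[C@@](C)(O)[C@@H]1C(O)Cc1ccccc1F
F4 | step 5 | (1R,2R,3R)-2-[(2-fluorophenyl)acetyl]-3-hydroxy-1,3-dimethylcyclohexane-1-carbonitrile | N#C[C@]1(C)CCC[C@@](C)(O)[C@@H]1C(=O)Cc1ccccc1F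
F5 | step 9 | (3R,3aS,4R,7aR)-4-hydroxy-3-({(1R)-1-[1-hydroxy-3-(trimethylsilyl)prop-2-yn-1-yl]-2-oxocyclohex-4-en-1-yl}methyl)-4,7a-dimethylhexahydro-2-benzofuran-1(3H)-one (carbinol epimers) | C[Si](C)(C)C#CC(O)[C@]1(C[C@H]2OC(=O)[C@]3(C)CCC[C@@](C)(O)[C@H]23)CC=CCC1=O
F6 | step 12 | (3R,3aS,4R,7aR)-4-hydroxy-3-({(1R,5R,7S)-7-hydroxy-2-oxo-6-[(tributylstannyl)methylidene]bicyclo[3.2.1]octan-1-yl}methyl)-4,7a-dimethylhexahydro-2-benzofuran-1(3H)-one | CCCC[Sn](CCCC)(CCCC)C=C1[C@@H]2CCC(=O)[C@@](C[C@H]3OC(=O)[C@]4(C)CCC[C@@](C)(O)[C@H]34)(C2)[C@@H]1O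
F7 | step 12 | (3R,3aS,4R,7aR)-4-hydroxy-3-{[(1R,5R,7R)-7-hydroxy-6-methylidene-2-oxobicyclo[3.2.1]octan-1-yl]methyl}-4,7a-dimethylhexahydro-2-benzofuran-1(3H)-one | C=C1[C@@H]2CCC(=O)[C@@](C[C@H]3OC(=O)[C@]4(C)CCC[C@@](C)(O)[C@H]34)(C2)[C@@H]1O
F8 | step 12 | (1R,5R,7R)-1-{[(1R,3aR,7R,7aS)-7-hydroxy-3a,7-dimethyl-3-oxooctahydro-2-benzofuran-1-yl]methyl}-6-methylidene-2-oxobicyclo[3.2.1]octan-7-yl acetate | C=C1[C@@H]2CCC(=O)[C@@](C[C@H]3OC(=O)[C@]4(C)CCC[C@@](C)(O)[C@H]34)(C2)[C@@H]1OC(C)=O
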